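The flavanone is disconnected at C2–aryl (late asymmetric conjugate arylation of a chromone) and at the biaryl axis (Negishi coupling of a 3-zincated flavone with a 6-iodochromone). The pyranone ring C is not closed as a six-membered ring. The key step exploits the 1,3-relationship in ring C between C2, bound to ring oxygen O1, and the aryl ketone carbon C4: a siloxycyclopropane fused across the furan C=C bond of a dearomatized 3-siloxybenzofuran is oxidized by FeCl3, the bond shared by both small rings breaks, and the five-membered furanone ring becomes the six-membered chromone by insertion of the cyclopropane CH2 as C3.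

Key step: step 4

Assumption: the hindered biaryl axis (flavone C3–flavanone C6) has no specified configuration in the target and is treated as an equilibrating element; C2, assigned (R) from the given structure, is the only stereocentre controlled.

Step 1
Reactants: 1 4,6-dihydroxybenzofuran-3(2H)-one
Product: 2 6-(benzyloxy)-4-hydroxybenzofuran-3(2H)-one
Conditions: BnBr (1.05 equiv), K2CO3 (1.1 equiv), DMF, 0 °C → rt
Reagents that add atoms: benzyl bromide, BrCc1ccccc1
Why: Williamson etherification, in which the 6-OH is the more acidic, non-chelated vinylogous acid while the 4-OH is hydrogen-bonded to the C3 carbonyl, so one equivalent of base and bromide should alkylate O6 selectively.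

Step 2
Reactants: 2 6-(benzyloxy)-4-hydroxybenzofuran-3(2H)-one
Product: 3 6-(benzyloxy)-3,4-bis(trimethylsilyloxy)-1-benzofuran
Conditions: TMSOTf (2.3 equiv), Et3N, CH2Cl2, 0 °C
Reagents that add atoms: trimethylsilyl trifluoromethanesulfonate, C[Si](C)(C)OS(=O)(=O)C(F)(F)F
Why: Soft enolization and O-silylation, in which the coumaranone enolizes readily to the aromatic 3-silyloxybenzofuran and the phenol is silylated in the same operation, so that no acidic proton remains for the zinc carbenoid.

Step 3
Reactants: 3 6-(benzyloxy)-3,4-bis(trimethylsilyloxy)-1-benzofuran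
Product: 4 racemic cis-fused 4-(benzyloxy)-6,6b-bis(trimethylsilyloxy)-1a,6b-dihydro-1H-cyclopropa[b][1]benzofuran
Conditions: Et2Zn, CH2I2, CH2Cl2, 0 °C → rt
Reagents that add atoms: diiodomethane, ICI
Why: Simmons–Smith cyclopropanation (Furukawa variant), in which the electrophilic zinc carbenoid adds cis to the very electron-rich enol ether C=C bond flanked by two oxygens and dearomatizes only the furan ring; the two new stereocentres form as a racemic cis pair and are erased in step 4.

Step 4
Reactants: 4 racemic cis-fused 4-(benzyloxy)-6,6b-bis(trimethylsilyloxy)-1a,6b-dihydro-1H-cyclopropa[b][1]benzofuran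
Product: 6 7-(benzyloxy)-5-hydroxy-4H-chromen-4-one, via 2-chlorochromanone 5 (not isolated)
Conditions: FeCl3 (2.5 equiv), DMF, 0 °C → rt; then NaOAc, 50 °C; aq. HCl work-up
Reagents that add atoms: none
Why: FeCl3 turns the cyclopropyl silyl ether into an alkoxide of trivalent iron, inner-sphere electron transfer gives the cyclopropyloxy radical, and β-scission of the bond common to the three- and five-membered rings gives the ring-enlarged C2 radical, which takes chlorine from a second FeCl3 to give 5, from which acetate removes HCl to give the chromone. The closest known reaction type is the Saegusa–Ito ring enlargement of 1-siloxybicyclo[n.1.0]alkanes to 2-cycloalkenones. No ring is closed by bond formation: the pyranone arises by ring expansion when the zero-atom bridge of the 2-oxabicyclo[3.1.0]hexane core is cut, so that the furan ring gains the cyclopropane CH2 as C3. No stereocentre is formed, and both cyclopropane centres end as sp2 carbons. The step needs cleavage of the internal and not the external cyclopropane bond, which is secured by O1 (α-aryloxy stabilization of the C2 radical) and by conjugation of the new ketone with ring A, whereas the alternative would give a primary radical.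

Step 5
Reactants: 6 7-(benzyloxy)-5-hydroxy-4H-chromen-4-one
Product: 7 7-(benzyloxy)-5-hydroxy-6-iodo-4H-chromen-4-one
Conditions: BnMe3N+ ICl2−, CaCO3, CH2Cl2/MeOH, rt
Reagents that add atoms: benzyltrimethylammonium dichloroiodate, C[N+](C)(C)Cc1ccccc1.Cl[I-]Cl
Why: Electrophilic aromatic iodination, in which the free, chelated 5-OH directs the iodonium equivalent to its ortho position C6 (the pattern of 5-hydroxy-7-alkoxyflavones, whereas 5-O-alkylated analogues react at C8) and the electron-poor C2=C3 bond is left alone.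

Step 6
Reactants: 7 7-(benzyloxy)-5-hydroxy-6-iodo-4H-chromen-4-one; 8 5,7-dimethoxy-2-(4-methoxyphenyl)-4H-chromen-4-one
Product: 11 7-(benzyloxy)-6-[5,7-dimethoxy-2-(4-methoxyphenyl)-4-oxo-4H-chromen-3-yl]-5-hydroxy-4H-chromen-4-one, via 3-lithioflavone 9 (not isolated), via flavonylzinc chloride 10 (not isolated)
Conditions: 8 (2.4 equiv), LiN(i-Pr)2 (2.3 equiv), THF, −78 °C; ZnCl2, −78 °C → rt; then 7, Pd2(dba)3 (2.5 mol %), SPhos (10 mol %), THF, 60 °C
Reagents that add atoms: none
Why: Negishi coupling, in which carbonyl-directed C3 lithiation of the flavone, transmetalation to zinc and palladium/SPhos-catalysed coupling with the aryl iodide should form the hindered biaryl bond under base-free conditions that the chromone tolerates, one extra equivalent of 10 converting the 5-OH into its zinc phenoxide and returning 8.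

Step 7
Reactants: 11 7-(benzyloxy)-6-[5,7-dimethoxy-2-(4-methoxyphenyl)-4-oxo-4H-chromen-3-yl]-5-hydroxy-4H-chromen-4-one; 12 4-(benzyloxy)phenylboronic acid
Product: 13 (2R)-7-(benzyloxy)-2-[4-(benzyloxy)phenyl]-6-[5,7-dimethoxy-2-(4-methoxyphenyl)-4-oxo-4H-chromen-3-yl]-5-hydroxy-2,3-dihydro-4H-chromen-4-one
Conditions: Pd(OCOCF3)2 (10 mol %), (S)-t-BuPyOx (12 mol %), NH4PF6, H2O, ClCH2CH2Cl, 60 °C
Reagents that add atoms: none
Why: Palladium-catalysed asymmetric conjugate addition of an arylboronic acid to a chromone, in which the cationic arylpalladium–PyOx complex adds only to the unsubstituted C2=C3 bond (the 2,3-diarylchromone is inert) and the tert-butyl group of the ligand selects the enone face, the (S)-ligand being expected by analogy with cyclic enones to give (2R), with the antipodal ligand used if the sense proves opposite.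

Step 8
Reactants: 13 (2R)-7-(benzyloxy)-2-[4-(benzyloxy)phenyl]-6-[5,7-dimethoxy-2-(4-methoxyphenyl)-4-oxo-4H-chromen-3-yl]-5-hydroxy-2,3-dihydro-4H-chromen-4-one
Product: 14 (2R)-5,7-dihydroxy-6-[5-hydroxy-7-methoxy-2-(4-methoxyphenyl)-4-oxo-4H-chromen-3-yl]-2-(4-hydroxyphenyl)-2,3-dihydro-4H-chromen-4-one
Conditions: BCl3, C6HMe5, CH2Cl2, −78 °C → rt
Reagents that add atoms: none
Why: Lewis-acid ether cleavage, in which BCl3 with pentamethylbenzene as benzyl cation scavenger should remove both benzyl ethers at low temperature and, on warming, only the methyl ether peri to the flavone carbonyl (chelation-assisted), leaving the 7- and 4'-methoxy groups and, under these non-basic conditions, the C2 stereocentre untouched.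

Compound list
1 | 4,6-dihydroxybenzofuran-3(2H)-one | O=C1COc2cc(O)cc(O)c21 | starting material
2 | 6-(benzyloxy)-4-hydroxybenzofuran-3(2H)-one | O=C1COc2cc(OCc3ccccc3)cc(O)c21 | intermediate
3 | 6-(benzyloxy)-3,4-bis(trimethylsilyloxy)-1-benzofuran | C[Si](C)(C)Oc1coc2cc(OCc3ccccc3)cc(O[Si](C)(C)C)c12 | intermediate
4 | racemic cis-fused 4-(benzyloxy)-6,6b-bis(trimethylsilyloxy)-1a,6b-dihydro-1H-cyclopropa[b][1]benzofuran | C[Si](C)(C)OC12CC1Oc1cc(OCc3ccccc3)cc(O[Si](C)(C)C)c12 | intermediate
5 | 7-(benzyloxy)-2-chloro-5-(trimethylsilyloxy)-2,3-dihydro-4H-chromen-4-one (not isolated) | C[Si](C)(C)Oc1cc(OCc2ccccc2)cc2OC(Cl)CC(=O)c12 | intermediate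
6 | 7-(benzyloxy)-5-hydroxy-4H-chromen-4-one | O=c1ccoc2cc(OCc3ccccc3)cc(O)c12 | intermediate
7 | 7-(benzyloxy)-5-hydroxy-6-iodo-4H-chromen-4-one | O=c1ccoc2cc(OCc3ccccc3)c(I)c(O)c12 | intermediate
8 | 5,7-dimethoxy-2-(4-methoxyphenyl)-4H-chromen-4-one (4',5,7-trimethoxyflavone) | COc1ccc(-c2cc(=O)c3c(OC)cc(OC)cc3o2)cc1 | starting material
9 | 3-lithio-5,7-dimethoxy-2-(4-methoxyphenyl)-4H-chromen-4-one (not isolated) | COc1ccc(-c2oc3cc(OC)cc(OC)c3c(=O)c2[Li])cc1 | intermediate
10 | [5,7-dimethoxy-2-(4-methoxyphenyl)-4-oxo-4H-chromen-3-yl]zinc chloride (not isolated) | COc1ccc(-c2oc3cc(OC)cc(OC)c3c(=O)c2[Zn]Cl)cc1 | intermediate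
11 | 7-(benzyloxy)-6-[5,7-dimethoxy-2-(4-methoxyphenyl)-4-oxo-4H-chromen-3-yl]-5-hydroxy-4H-chromen-4-one | COc1ccc(-c2oc3cc(OC)cc(OC)c3c(=O)c2-c2c(O)c3c(=O)ccoc3cc2OCc2ccccc2)cc1 | intermediate
12 | 4-(benzyloxy)phenylboronic acid | OB(O)c1ccc(OCc2ccccc2)cc1 | starting material
13 | (2R)-7-(benzyloxy)-2-[4-(benzyloxy)phenyl]-6-[5,7-dimethoxy-2-(4-methoxyphenyl)-4-oxo-4H-chromen-3-yl]-5-hydroxy-2,3-dihydro-4H-chromen-4-one | COc1ccc(-c2oc3cc(OC)cc(OC)c3c(=O)c2-c2c(OCc4ccccc4)cc3c(c2O)C(=O)C[C@H](c2ccc(OCc4ccccc4)cc2)O3)cc1 | intermediate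
14 | (2R)-5,7-dihydroxy-6-[5-hydroxy-7-methoxy-2-(4-methoxyphenyl)-4-oxo-4H-chromen-3-yl]-2-(4-hydroxyphenyl)-2,3-dihydro-4H-chromen-4-one | COc1ccc(-c2oc3cc(OC)cc(O)c3c(=O)c2-c2c(O)cc3c(c2O)C(=O)C[C@H](c2ccc(O)cc2)O3)cc1 | target

Total step count: 8. Longest linear sequence: 8 steps (1 → 14); flavone 8 and boronic acid 12 enter as purchased materials.

Steps most likely to fail

Step 6 (Negishi coupling). Transmetalation and reductive elimination at the tetra-ortho-substituted axis may be slower than protonation of the zinc reagent by the 5-OH, so that 8 is merely returned. The fallback reverses the polarity, sets out from 8 and 7 and comes back at 11. Compound 8 is lithiated as in step 6 and quenched with I2 to give 3-iodo-5,7-dimethoxy-2-(4-methoxyphenyl)-4H-chromen-4-one F1. Compound 7 is converted by Miyaura borylation (B2pin2, PdCl2(dppf), KOAc, dioxane) into 7-(benzyloxy)-5-hydroxy-6-(4,4,5,5-tetramethyl-1,3,2-dioxaborolan-2-yl)-4H-chromen-4-one F2. Suzuki coupling of F1 with F2 (Pd(OAc)2, SPhos, K3PO4, toluene/H2O) should then give 11. The electron-rich ring now acts as the nucleophile and the vinylogous acyl iodide as the electrophile, and boron is indifferent to the phenol.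

Step 7 (asymmetric conjugate arylation). The electron-rich, 6-aryl-substituted chromone may convert incompletely, or the catalyst may discriminate its faces poorly. The fallback sets the stereocentre by hydride delivery instead of aryl delivery, sets out from 11 and comes back at 13. Oxidative Heck-type arylation of 11 with 12 (Pd(OCOCF3)2, benzoquinone, dioxane) should give 7-(benzyloxy)-2-[4-(benzyloxy)phenyl]-6-[5,7-dimethoxy-2-(4-methoxyphenyl)-4-oxo-4H-chromen-3-yl]-5-hydroxy-4H-chromen-4-one F3. Enantioselective conjugate reduction with a chiral copper hydride (Cu(OAc)2, the DTBM-SEGPHOS enantiomer that delivers hydride to the face giving 2R, (EtO)2MeSiH, t-BuOH, THF) should then give 13. Only the trisubstituted C2=C3 bond of the new flavone ring is accessible to the hydride; the 2,3-diaryl one is not.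

Step 3 (cyclopropanation). Methylene transfer to the furan double bond may be sluggish, or zinc iodide may strip the trimethylsilyl groups before transfer. The fallback is a halocarbene ring expansion that sets out from 3, comes back at 6 and replaces steps 3 and 4. Dichlorocarbene from Cl3CCO2Na (DME, reflux) adds to 3 to give 4-(benzyloxy)-1,1-dichloro-6,6b-bis(trimethylsilyloxy)-1a,6b-dihydro-1H-cyclopropa[b][1]benzofuran F4. F4 opens in the same flask, with loss of chloride and silyl, to 7-(benzyloxy)-3-chloro-5-hydroxy-4H-chromen-4-one F5. Reductive dechlorination (Pd(PPh3)4, HCO2Na, DMF) should give 6. The five-to-six ring expansion of the furan ring is retained.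

Further compounds
F1 | step 6 | 3-iodo-5,7-dimethoxy-2-(4-methoxyphenyl)-4H-chromen-4-one | COc1ccc(-c2oc3cc(OC)cc(OC)c3c(=O)c2I)cc1
F2 | step 6 | 7-(benzyloxy)-5-hydroxy-6-(4,4,5,5-tetramethyl-1,3,2-dioxaborolan-2-yl)-4H-chromen-4-one | O=c1ccoc2cc(OCc3ccccc3)c(B3OC(C)(C)C(C)(C)O3)c(O)c12
F3 | step 7 | 7-(benzyloxy)-2-[4-(benzyloxy)phenyl]-6-[5,7-dimethoxy-2-(4-methoxyphenyl)-4-oxo-4H-chromen-3-yl]-5-hydroxy-4H-chromen-4-one | COc1ccc(-c2oc3cc(OC)cc(OC)c3c(=O)c2-c2c(OCc4ccccc4)cc3oc(-c4ccc(OCc5ccccc5)cc4)cc(=O)c3c2O)cc1
F4 | step 3 | 4-(benzyloxy)-1,1-dichloro-6,6b-bis(trimethylsilyloxy)-1a,6b-dihydro-1H-cyclopropa[b][1]benzofuran | C[Si](C)(C)OC12C(Cl)(Cl)C1Oc1cc(OCc3ccccc3)cc(O[Si](C)(C)C)c12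
F5 | step 3 | 7-(benzyloxy)-3-chloro-5-hydroxy-4H-chromen-4-one | O=c1c(Cl)coc2cc(OCc3ccccc3)cc(O)c12
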